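The route rests on disconnecting the bond between C2 of the pyran (C) ring and C1' of the 3-hydroxy-4-methoxyphenyl (B) ring. The precursor is a 2,3-dihydroxychroman lactol with the (3R) centre from methyl (R)-glycidate; it is condensed with the B-ring boronic acid to a cis-fused cyclic boronate. Lewis acid ionization at C2 then gives an oxocarbenium ion, and the aryl group migrates from boron to C2. The step exploits the cis relationship between O3 and the C2 aryl on the C ring: O3 holds boron and delivers the B ring to its own face, so one operation joins both halves, sets C2 and frees O3 for galloylation.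

Key step: step 5

Remark: compounds 1, 3, 10 and 13 are taken as commercially available; all phenols are carried as benzyl ethers and released together in the last step.

Step 1
Reactants: 1 3,5-bis(benzyloxy)phenol
Product: 2 1,3-bis(benzyloxy)-5-(methoxymethoxy)benzene
Conditions: MOMCl, i-Pr2NEt, CH2Cl2, 0 °C to rt
Reagents that add atoms: chloromethyl methyl ether, COCCl
Why: O-alkylation of the phenol (MOM ether formation) should proceed cleanly; the MOM group is the directing group for step 2 and is acid-labile.

Step 2
Reactants: 2 1,3-bis(benzyloxy)-5-(methoxymethoxy)benzene; 3 methyl (2R)-oxirane-2-carboxylate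
Product: 6 methyl (2R)-3-[2,4-bis(benzyloxy)-6-(methoxymethoxy)phenyl]-2-hydroxypropanoate, via aryllithium 4 (not isolated), via arylmagnesium bromide 5 (not isolated)
Conditions: n-BuLi, TMEDA, THF, 0 °C; MgBr2·OEt2, −40 °C; CuI (10 mol%), then 3, −40 to −10 °C; aq. NH4Cl
Reagents that add atoms: none
Why: Directed ortho-metalation should occur between OMOM (the strongest director) and OBn, and Cu(I)-catalysed SN2 opening of the glycidate at its CH2 terminus by the hindered aryl Grignard should outrun attack on the ester; the glycidate stereocentre is not touched, so (R) is carried over.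

Step 3
Reactants: 6 methyl (2R)-3-[2,4-bis(benzyloxy)-6-(methoxymethoxy)phenyl]-2-hydroxypropanoate
Product: 8 (3R)-5,7-bis(benzyloxy)-3-hydroxychroman-2-one, via phenol ester 7 (not isolated)
Conditions: TsOH·H2O (cat.), MeOH, 50 °C; then toluene, 80 °C (MeOH distilled off)
Reagents that add atoms: none
Why: Acid-catalysed acetal exchange should remove the MOM group (trapped by methanol), and the freed phenol should lactonise onto the methyl ester to the six-membered dihydrocoumarin; no bond at the stereocentre is broken.

Step 4
Reactants: 8 (3R)-5,7-bis(benzyloxy)-3-hydroxychroman-2-one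
Product: 9 (3R)-5,7-bis(benzyloxy)chromane-2,3-diol (mixture at C2)
Conditions: DIBAL-H (2.3 equiv), CH2Cl2, −78 °C; Rochelle salt
Reagents that add atoms: none
Why: Partial reduction of a lactone to the lactol by DIBAL-H at low temperature; the first equivalent is consumed by the 3-OH and the aluminium hemiacetal should survive until work-up, leaving C3 untouched.

Step 5
Reactants: 9 (3R)-5,7-bis(benzyloxy)chromane-2,3-diol; 10 [3-(benzyloxy)-4-methoxyphenyl]boronic acid
Product: 12 (2R,3R)-5,7-bis(benzyloxy)-2-[3-(benzyloxy)-4-methoxyphenyl]chroman-3-ol, via cyclic boronate 11 (not isolated)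
Conditions: 10 (1.5 equiv), 4 Å MS, CH2Cl2, rt; then BF3·OEt2 (1.5 equiv), 0.02 M, −78 to −20 °C; aq. NaHCO3
Reagents that add atoms: none
Why: Proposed new method: the lactol anomers equilibrate and the 2,3-cis diol condenses with the boronic acid to the cis-fused dioxaborolane 11; BF3 then ionises the anomeric C2–O bond to a chroman-2-yl oxocarbenium ion while boron stays on O3 as a four-coordinate borate, whose aryl group migrates through its ipso carbon to C2 via a five-membered cyclic transition state (C2–C3–O3–B–C1'), and aqueous work-up hydrolyses the O3–B bond. The closest known reactions are the Petasis borono-Mannich reaction of α-hydroxy aldehydes, the hydroxyl-directed cis-selective addition of aryl and alkenyl boronates to cyclic N-acyliminium ions, and boronate addition to 2H-chromene acetals; a saturated chroman lactol with a directing 3-hydroxyl is the new element. No ring of the product is closed here; the dioxaborolane ring of 11 forms by condensation and is opened again. The new C2 stereocentre is controlled by the existing C3 centre, because the aryl group can only be delivered to the face that carries O3, which gives the 2,3-cis (2R,3R) arrangement. The step needs ipso transfer, fixed by the C–B bond para to the methoxy group, and it needs tethered delivery to outrun attack of the electron-rich A ring of a second molecule on the cation, which pre-formation of 11, high dilution and low temperature should secure.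

Step 6
Reactants: 12 (2R,3R)-5,7-bis(benzyloxy)-2-[3-(benzyloxy)-4-methoxyphenyl]chroman-3-ol; 13 3,4,5-tris(benzyloxy)benzoyl chloride
Product: 14 (2R,3R)-5,7-bis(benzyloxy)-2-[3-(benzyloxy)-4-methoxyphenyl]chroman-3-yl 3,4,5-tris(benzyloxy)benzoate
Conditions: Et3N, DMAP (cat.), CH2Cl2, 0 °C to rt
Reagents that add atoms: none
Why: DMAP-catalysed acylation of the secondary (axial) alcohol by an acid chloride should give the ester without touching either stereocentre.

Step 7
Reactants: 14 (2R,3R)-5,7-bis(benzyloxy)-2-[3-(benzyloxy)-4-methoxyphenyl]chroman-3-yl 3,4,5-tris(benzyloxy)benzoate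
Product: 15 4'-O-methylepicatechin-3-O-gallate, (2R,3R)-5,7-dihydroxy-2-(3-hydroxy-4-methoxyphenyl)chroman-3-yl 3,4,5-trihydroxybenzoate
Conditions: H2 (1 atm), Pd(OH)2/C, THF/MeOH, rt
Reagents that add atoms: none
Why: Catalytic hydrogenolysis should cleave all six benzyl aryl ethers under neutral conditions, while the methyl ether, the ester and both stereocentres remain.

Compound list
1 | 3,5-bis(benzyloxy)phenol | Oc1cc(OCc2ccccc2)cc(OCc2ccccc2)c1 | starting material
2 | 1,3-bis(benzyloxy)-5-(methoxymethoxy)benzene | COCOc1cc(OCc2ccccc2)cc(OCc2ccccc2)c1 | intermediate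
3 | methyl (2R)-oxirane-2-carboxylate (methyl (R)-glycidate) | COC(=O)[C@H]1CO1 | starting material
4 | [2,4-bis(benzyloxy)-6-(methoxymethoxy)phenyl]lithium | [Li]c1c(OCOC)cc(OCc2ccccc2)cc1OCc1ccccc1 | intermediate
5 | [2,4-bis(benzyloxy)-6-(methoxymethoxy)phenyl]magnesium bromide | Br[Mg]c1c(OCOC)cc(OCc2ccccc2)cc1OCc1ccccc1 | intermediate
6 | methyl (2R)-3-[2,4-bis(benzyloxy)-6-(methoxymethoxy)phenyl]-2-hydroxypropanoate | COC(=O)[C@H](O)Cc1c(OCOC)cc(OCc2ccccc2)cc1OCc1ccccc1 | intermediate
7 | methyl (2R)-3-[2,4-bis(benzyloxy)-6-hydroxyphenyl]-2-hydroxypropanoate | COC(=O)[C@H](O)Cc1c(O)cc(OCc2ccccc2)cc1OCc1ccccc1 | intermediate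
8 | (3R)-5,7-bis(benzyloxy)-3-hydroxychroman-2-one | O[C@@H]1Cc2c(OCc3ccccc3)cc(OCc3ccccc3)cc2OC1=O | intermediate
9 | (3R)-5,7-bis(benzyloxy)chromane-2,3-diol (C2 mixture) | O[C@@H]1Cc2c(OCc3ccccc3)cc(OCc3ccccc3)cc2OC1O | intermediate
10 | [3-(benzyloxy)-4-methoxyphenyl]boronic acid | COc1ccc(B(O)O)cc1OCc1ccccc1 | starting material
11 | cis-fused cyclic aryl boronate of 9 (2,3-O-arylboranediyl; 2S,3R in chroman numbering) | COc1ccc(B2O[C@@H]3Cc4c(OCc5ccccc5)cc(OCc5ccccc5)cc4O[C@@H]3O2)cc1OCc1ccccc1 | intermediate
12 | (2R,3R)-5,7-bis(benzyloxy)-2-[3-(benzyloxy)-4-methoxyphenyl]chroman-3-ol | COc1ccc([C@H]2Oc3cc(OCc4ccccc4)cc(OCc4ccccc4)c3C[C@H]2O)cc1OCc1ccccc1 | intermediate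
13 | 3,4,5-tris(benzyloxy)benzoyl chloride | O=C(Cl)c1cc(OCc2ccccc2)c(OCc2ccccc2)c(OCc2ccccc2)c1 | starting material
14 | (2R,3R)-5,7-bis(benzyloxy)-2-[3-(benzyloxy)-4-methoxyphenyl]chroman-3-yl 3,4,5-tris(benzyloxy)benzoate | COc1ccc([C@H]2Oc3cc(OCc4ccccc4)cc(OCc4ccccc4)c3C[C@H]2OC(=O)c2cc(OCc3ccccc3)c(OCc3ccccc3)c(OCc3ccccc3)c2)cc1OCc1ccccc1 | intermediate
15 | 4'-O-methylepicatechin-3-O-gallate | COc1ccc([C@H]2Oc3cc(O)cc(O)c3C[C@H]2OC(=O)c2cc(O)c(O)c(O)c2)cc1O | target

Total step count: 7. Longest linear sequence: 7 steps (1 to 15).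

Steps most likely to fail

1. Step 5 (proposed new method). The cation at C2 may be intercepted by the electron-rich A ring of a second molecule (oligomerisation). The electron-rich boronic acid may protodeboronate. The C3 centre may be lost by enolisation of the α-hydroxy oxocarbenium ion or open-chain aldehyde, and untethered aryl transfer would erode the cis selectivity.
Fallback, known chemistry (intramolecular aryl delivery from an O-arylsilyl group to the neighbouring oxocarbenium carbon by ipso-substitution, as used for 1,2-cis C-aryl glycosides), setting out from 9 and returning at 12. Lactol 9 is converted with MeOH/PPTS into (3R)-5,7-bis(benzyloxy)-2-methoxychroman-3-ol F1. Commercial 2-(benzyloxy)-4-bromo-1-methoxybenzene is exchanged with n-BuLi at −78 °C to [3-(benzyloxy)-4-methoxyphenyl]lithium F2, which is quenched with excess Me2SiCl2 to chloro[3-(benzyloxy)-4-methoxyphenyl]dimethylsilane F3. Silylation of F1 with F3 (imidazole, DMF) should give the 3-O-[aryl(dimethyl)silyl] ether F4. Catalytic TMSOTf in CH2Cl2 at −78 °C should ionise the acetal, and the silicon-bearing ipso carbon (para to OMe) should attack C2 through a five-membered spiro transition state, which can only give the cis product, formed as its 3-O-(methoxydimethylsilyl) ether F5. Methanolysis (K2CO3, MeOH) should release 12.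

2. Step 2. Metalation may occur between the two benzyloxy groups or at a benzylic CH2 (followed by Wittig rearrangement), and the hindered aryl-metal may open the epoxide slowly or attack the ester instead.
Fallback, setting out from 1 and returning at 8: the C3 oxygen is introduced on a preformed lactone instead of coming from the chiral pool. Acid-catalysed hydroarylation–lactonisation of 1 with acrylic acid (cat. TfOH or Amberlyst-15, toluene) should give 5,7-bis(benzyloxy)chroman-2-one F6. Its sodium enolate (NaHMDS, THF, −78 °C) would be hydroxylated with the enantiomer of (camphorsulfonyl)oxaziridine that gives the (R)-alcohol, leading to 8; the enantiomeric purity would have to be raised by crystallisation.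

3. Step 4. The aluminium hemiacetal of the aryl lactone may collapse early and be reduced further to the diol, and the α-hydroxy aldehyde form of 9 may epimerise or isomerise during work-up.
Fallback, setting out from 6 and returning at 9: full reduction followed by selective re-oxidation. LiBH4 in THF should give (2R)-3-[2,4-bis(benzyloxy)-6-(methoxymethoxy)phenyl]propane-1,2-diol F7. TEMPO (cat.)/PhI(OAc)2 should oxidise only the primary alcohol to (2R)-3-[2,4-bis(benzyloxy)-6-(methoxymethoxy)phenyl]-2-hydroxypropanal F8. Aqueous HCl in THF should then remove the MOM group and let the phenol close onto the aldehyde to lactol 9.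

Further compounds
F1 | step 5 | (3R)-5,7-bis(benzyloxy)-2-methoxychroman-3-ol | COC1Oc2cc(OCc3ccccc3)cc(OCc3ccccc3)c2C[C@H]1O
F2 | step 5 | [3-(benzyloxy)-4-methoxyphenyl]lithium | COc1ccc([Li])cc1OCc1ccccc1
F3 | step 5 | chloro[3-(benzyloxy)-4-methoxyphenyl]dimethylsilane | COc1ccc([Si](C)(C)Cl)cc1OCc1ccccc1
F4 | step 5 | (3R)-5,7-bis(benzyloxy)-2-methoxychroman-3-yl [3-(benzyloxy)-4-methoxyphenyl]dimethylsilyl ether | COC1Oc2cc(OCc3ccccc3)cc(OCc3ccccc3)c2C[C@H]1O[Si](C)(C)c1ccc(OC)c(OCc2ccccc2)c1
F5 | step 5 | 3-O-(methoxydimethylsilyl) ether of 12 | COc1ccc([C@H]2Oc3cc(OCc4ccccc4)cc(OCc4ccccc4)c3C[C@H]2O[Si](C)(C)OC)cc1OCc1ccccc1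
F6 | step 2 | 5,7-bis(benzyloxy)chroman-2-one | O=C1CCc2c(OCc3ccccc3)cc(OCc3ccccc3)cc2O1
F7 | step 4 | (2R)-3-[2,4-bis(benzyloxy)-6-(methoxymethoxy)phenyl]propane-1,2-diol | OC[C@H](O)Cc1c(OCOC)cc(OCc2ccccc2)cc1OCc1ccccc1
F8 | step 4 | (2R)-3-[2,4-bis(benzyloxy)-6-(methoxymethoxy)phenyl]-2-hydroxypropanal | O=C[C@H](O)Cc1c(OCOC)cc(OCc2ccccc2)cc1OCc1ccccc1
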